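**Plan**

- Guaiane numbering: ring A is the cyclopentenone C1–C5, ring B the seven-membered ring C1, C5–C10, and C11 the acetoxylated side-chain carbon. The retrosynthesis cuts the C8–O methacrylate first, then C7–C8 together with C11–OAc, then the prenyl arm on C5 (C7=C11 and C5–C6), and last C1–C10.
- Enabling feature: in ring B, C7 and C8 are neighbouring stereocentres, C7 carrying the tertiary acetoxy carbon C11 and C8 a secondary oxygen. This is the pattern a C8 aldehyde leaves when the C7=C11 prenyl alkene adds to it and acetate caps C11, and ring A holds the two arms side by side on C1 and C5.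
- Forward: ring A is bought. The C10–C9–C8 aldehyde chain is attached at C1 by a Mukaiyama–Michael addition, the C5 arm by Stork–Danheiser allylation and cross-metathesis to prenyl, ring B is then closed by the Prins step, and the methacrylate goes on last.
- Stereochemistry: C10 comes from the imidazolidinone catalyst, C1 from the simple diastereoselection of the same step, and C7 and C8 from the Prins closure under control of C1 and C10.

Key step: step 6

Remark: the target is (1R,7S,8R,10S) in guaiane numbering, that is H-1, the C10 methyl, the C8 oxygen and the C7 side chain lie on one face of ring B; all starting materials are taken as commercial.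

**Route**

Step 1
Reactants: 1 3-ethoxy-2-methylcyclopent-2-en-1-one
Product: 3 tert-butyl[(4-ethoxy-3-methylcyclopenta-1,3-dien-2-yl)oxy]dimethylsilane, via lithium dienolate 2 (not isolated)
Conditions: LiN(i-Pr)2, THF, −78 °C; t-BuMe2SiCl, DMPU, −78 → 0 °C; non-aqueous work-up
Reagents that add atoms: tert-butyldimethylsilyl chloride, CC(C)(C)[Si](C)(C)Cl
Why: Kinetic deprotonation of the vinylogous ester at its α′-methylene followed by O-silylation (silyl enol ether formation) gives the 2-silyloxydiene whose unsubstituted ring CH is the nucleophilic terminus; no stereocentre is formed.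

Step 2
Reactants: 3 tert-butyl[(4-ethoxy-3-methylcyclopenta-1,3-dien-2-yl)oxy]dimethylsilane; 4 (E)-but-2-enal
Product: 5 (3S)-3-[(1R)-4-ethoxy-3-methyl-2-oxocyclopent-3-en-1-yl]butanal
Conditions: (2R,5R)-5-benzyl-2-tert-butyl-3-methylimidazolidin-4-one (20 mol %), 2,4-dinitrobenzoic acid (20 mol %), CH2Cl2, H2O (2 equiv), −50 °C
Reagents that add atoms: none
Why: Iminium-catalysed Mukaiyama–Michael addition: the benzyl group of the (2R,5R)-imidazolidinone shields the Re face at C3 of the E-iminium ion of 4, so the ring CH of 3 adds to the Si face and sets C10 as S, while the synclinal open transition state of like topicity (Si face of the dienol ether carbon, usual for E-configured cyclic enol donors with E-acceptors) is expected to set C1 as R, and water removes the silyl group to release the vinylogous ester.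

Step 3
Reactants: 5 (3S)-3-[(1R)-4-ethoxy-3-methyl-2-oxocyclopent-3-en-1-yl]butanal
Product: 6 (5R)-5-[(2S)-4,4-diethoxybutan-2-yl]-3-ethoxy-2-methylcyclopent-2-en-1-one
Conditions: HC(OEt)3, EtOH, pyridinium p-toluenesulfonate (cat.), 0 °C → rt
Reagents that add atoms: triethyl orthoformate, CCOC(OCC)OCC
Why: Acid-catalysed acetalisation with an orthoformate is selective for the aldehyde over the vinylogous ester carbonyl, ethanol makes any exchange at the enol ether degenerate, and the acetal masks the aldehyde against the Grignard reagent of step 4; the mild acid does not enolise C1.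

Step 4
Reactants: 6 (5R)-5-[(2S)-4,4-diethoxybutan-2-yl]-3-ethoxy-2-methylcyclopent-2-en-1-one; 7 allylmagnesium bromide
Product: 9 (3S)-3-[(1R)-3-methyl-4-oxo-2-(prop-2-en-1-yl)cyclopent-2-en-1-yl]butanal, via tertiary allyl carbinol 8 (not isolated)
Conditions: CH2=CHCH2MgBr, THF, −78 → 0 °C; then 1 M HCl (aq), THF, rt
Reagents that add atoms: water, O
Why: Stork–Danheiser transposition: 1,2-addition of the allyl Grignard reagent to the vinylogous ester carbonyl gives carbinol 8, and aqueous acid then ionises it, hydrolyses the enol ether to the transposed enone and cleaves the acetal in one operation; C1 and C10 are not touched, and allyl is used in place of prenyl because a prenyl Grignard reagent would bond through its tertiary terminus.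

Step 5
Reactants: 9 (3S)-3-[(1R)-3-methyl-4-oxo-2-(prop-2-en-1-yl)cyclopent-2-en-1-yl]butanal; 10 2-methylbut-2-ene
Product: 11 (3S)-3-[(1R)-3-methyl-2-(3-methylbut-2-en-1-yl)-4-oxocyclopent-2-en-1-yl]butanal
Conditions: second-generation Grubbs catalyst RuCl2(=CHPh)(H2IMes)(PCy3) (5 mol %), 2-methylbut-2-ene (excess), CH2Cl2, rt
Reagents that add atoms: none
Why: Olefin cross-metathesis of the terminal alkene with 2-methylbut-2-ene exchanges the methylidene for an isopropylidene unit and so turns allyl into prenyl, while the tetrasubstituted enone alkene is inert and the aldehyde is tolerated.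

Step 6
Reactants: 11 (3S)-3-[(1R)-3-methyl-2-(3-methylbut-2-en-1-yl)-4-oxocyclopent-2-en-1-yl]butanal
Product: 12 2-[(5S,6R,8S,8aR)-6-hydroxy-3,8-dimethyl-2-oxo-4,5,6,7,8,8a-hexahydro-1H-azulen-5-yl]propan-2-yl acetate
Conditions: BF3·OEt2 (1.5 equiv), AcOH (20 equiv), CH2Cl2, −40 → 0 °C; aq. NaHCO3
Reagents that add atoms: acetic acid, CC(=O)O
Why: BF3 activates the C8 aldehyde, the less substituted terminus C7 of the trisubstituted alkene adds to it to form C7–C8, and acetic acid traps the tertiary C11 cation, so the C8 hydroxyl and the C11 acetate arise already differentiated (Prins cyclisation with carboxylate capture). The closest known reaction is the acid-mediated Prins cyclisation of citronellal to p-menthane-3,8-diol, of which this substrate is the one-carbon homologue. Ring B closes by a seven-membered attack that is exo with respect to both the carbonyl and the alkene (the oxygen and C11 stay outside the ring), helped by ring A, which fixes C1 and C5 and leaves only four freely rotating bonds in the tether. C8 is expected to be set by a chair-like transition state in which the C10 methyl and the C8–O bond are both pseudo-equatorial and hence cis, under control of the existing C10 and C1 centres. C7 is expected to be set by the synclinal approach in which the developing C11 cation lies next to the Lewis-acid-bound oxygen, the arrangement that gives the cis diol from citronellal, which places the C11 side chain cis to the C8 oxygen. The step needs bonding at C7 rather than C11, secured by the Markovnikov polarisation of the prenyl alkene, and activation of the aldehyde in preference to alkene protonation or the enone, secured by the higher electrophilicity of the BF3-bound aldehyde, the unreactive electron-poor C4=C5 bond and the low temperature.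

Step 7
Reactants: 12 2-[(5S,6R,8S,8aR)-6-hydroxy-3,8-dimethyl-2-oxo-4,5,6,7,8,8a-hexahydro-1H-azulen-5-yl]propan-2-yl acetate; 13 methacrylic anhydride
Product: 14 [(5S,6R,8S,8aR)-5-(2-acetyloxypropan-2-yl)-3,8-dimethyl-2-oxo-4,5,6,7,8,8a-hexahydro-1H-azulen-6-yl] 2-methylprop-2-enoate
Conditions: Et3N, 4-(dimethylamino)pyridine (cat.), CH2Cl2, 0 °C → rt
Reagents that add atoms: none
Why: Nucleophile-catalysed (Steglich-type) acylation of the only free hydroxyl with the anhydride leaves the C8–O bond intact, so C8 keeps its configuration, the tertiary acetate does not react, and low temperature limits base-induced acetyl migration.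

**Compound list**

1 | 3-ethoxy-2-methylcyclopent-2-en-1-one | CCOC1=C(C)C(=O)CC1 | starting material
2 | lithium 4-ethoxy-3-methylcyclopenta-1,3-dien-2-olate | [Li+].CCOC1=C(C)C([O-])=CC1 | intermediate
3 | tert-butyl[(4-ethoxy-3-methylcyclopenta-1,3-dien-2-yl)oxy]dimethylsilane | CCOC1=C(C)C(O[Si](C)(C)C(C)(C)C)=CC1 | intermediate
4 | (E)-but-2-enal | C/C=C/C=O | starting material
5 | (3S)-3-[(1R)-4-ethoxy-3-methyl-2-oxocyclopent-3-en-1-yl]butanal | O=CC[C@H](C)[C@H]1CC(OCC)=C(C)C1=O | intermediate
6 | (5R)-5-[(2S)-4,4-diethoxybutan-2-yl]-3-ethoxy-2-methylcyclopent-2-en-1-one | CCOC(OCC)C[C@H](C)[C@H]1CC(OCC)=C(C)C1=O | intermediate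
7 | allylmagnesium bromide | C=CC[Mg]Br | starting material
8 | (5R)-5-[(2S)-4,4-diethoxybutan-2-yl]-3-ethoxy-2-methyl-1-(prop-2-en-1-yl)cyclopent-2-en-1-ol (carbinol centre formed as a mixture, both epimers converge) | CCOC(OCC)C[C@H](C)[C@H]1CC(OCC)=C(C)C1(O)CC=C | intermediate
9 | (3S)-3-[(1R)-3-methyl-4-oxo-2-(prop-2-en-1-yl)cyclopent-2-en-1-yl]butanal | O=CC[C@H](C)[C@H]1CC(=O)C(C)=C1CC=C | intermediate
10 | 2-methylbut-2-ene | CC=C(C)C | starting material
11 | (3S)-3-[(1R)-3-methyl-2-(3-methylbut-2-en-1-yl)-4-oxocyclopent-2-en-1-yl]butanal | O=CC[C@H](C)[C@H]1CC(=O)C(C)=C1CC=C(C)C | intermediate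
12 | 2-[(5S,6R,8S,8aR)-6-hydroxy-3,8-dimethyl-2-oxo-4,5,6,7,8,8a-hexahydro-1H-azulen-5-yl]propan-2-yl acetate (11-acetoxy-8-hydroxyguai-4-en-3-one) | O[C@@H]1C[C@H](C)[C@H]2CC(=O)C(C)=C2C[C@@H]1C(C)(C)OC(C)=O | intermediate
13 | methacrylic anhydride | C=C(C)C(=O)OC(=O)C(C)=C | starting material
14 | [(5S,6R,8S,8aR)-5-(2-acetyloxypropan-2-yl)-3,8-dimethyl-2-oxo-4,5,6,7,8,8a-hexahydro-1H-azulen-6-yl] 2-methylprop-2-enoate | C=C(C)C(=O)O[C@@H]1C[C@H](C)[C@H]2CC(=O)C(C)=C2C[C@@H]1C(C)(C)OC(C)=O | target

**Count and risks**

Total steps: 7. Longest linear sequence: 7 steps (1 → 14).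

Steps most likely to fail:

Step 6. The tertiary cation may be reached by plain protonation of the prenyl alkene instead of by attack on the aldehyde, and the seven-membered closure may lose to elimination or oligomerisation. The aldehyde may also be attacked in the opposite facial sense, giving a trans C7/C8 pair, and the acetyl group may wander from O-11 to the free C8 hydroxyl under the acidic conditions. The fallback separates ring closure from oxygenation and sets out from 11. A Me2AlCl-promoted intramolecular carbonyl-ene reaction (CH2Cl2, −78 °C) forms the same C7–C8 bond and should give, as concerted ene closures normally do, the 7,8-trans isopropenyl alcohol F1. Mukaiyama hydration (Co(acac)2, PhSiH3, O2, i-PrOH) of the isopropenyl group gives the 8-epi diol F2. Mitsunobu esterification with methacrylic acid (PPh3, diisopropyl azodicarboxylate) inverts C8 and gives the 8-methacrylate with free tertiary hydroxyl F3. Acetylation of the tertiary alcohol (Ac2O, Sc(OTf)3 cat., MeCN, −20 °C) returns to the route at 14.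

Step 2. The electron-rich silyloxycyclopentadiene may undergo [4+2] cycloaddition with the iminium ion instead of conjugate addition, it may scramble by 1,5-hydrogen shift before it reacts, and the simple diastereoselection at C1 may be low. The fallback sets out from 1 through its lithium dienolate 2 and uses an auxiliary in place of the catalyst. The acceptor is the crotonoyl imide F4, made from (R)-4-phenyl-1,3-oxazolidin-2-one and crotonoyl chloride. Michael addition of 2 at −78 °C in THF through a lithium-chelated closed transition state, with the phenyl group shielding the Re face of the β-carbon, should give the syn imide adduct F5. Reductive removal of the auxiliary (LiBH4, H2O, Et2O, 0 °C), which leaves the vinylogous ester untouched, gives the primary alcohol F6, and oxidation (TEMPO, PhI(OAc)2, CH2Cl2) returns to the route at 5.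

Step 5. Ruthenium hydride species may move the skipped C7 double bond into conjugation with the enone across the doubly activated C6 methylene, or the exchange may stall before the trisubstituted alkene is reached. The fallback sets out from 6 and installs the prenyl group directly. Prenylbarium chloride (from 1-chloro-3-methylbut-2-ene and activated barium prepared from BaI2 and lithium biphenylide, THF, −78 °C) adds through its primary terminus to give the prenyl carbinol F7, and 1 M HCl then effects the same transposition and acetal cleavage as in step 4, returning to the route at 11.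

**Further compounds**

F1 | step 6 | (5R,6S,8S,8aR)-6-hydroxy-3,8-dimethyl-5-(prop-1-en-2-yl)-4,5,6,7,8,8a-hexahydroazulen-2(1H)-one | O[C@H]1C[C@H](C)[C@H]2CC(=O)C(C)=C2C[C@@H]1C(C)=C
F2 | step 6 | (5S,6S,8S,8aR)-6-hydroxy-5-(2-hydroxypropan-2-yl)-3,8-dimethyl-4,5,6,7,8,8a-hexahydroazulen-2(1H)-one | O[C@H]1C[C@H](C)[C@H]2CC(=O)C(C)=C2C[C@@H]1C(C)(C)O
F3 | step 6 | [(5S,6R,8S,8aR)-5-(2-hydroxypropan-2-yl)-3,8-dimethyl-2-oxo-4,5,6,7,8,8a-hexahydro-1H-azulen-6-yl] 2-methylprop-2-enoate | C=C(C)C(=O)O[C@@H]1C[C@H](C)[C@H]2CC(=O)C(C)=C2C[C@@H]1C(C)(C)O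
F4 | step 2 | (4R)-3-[(2E)-but-2-enoyl]-4-phenyl-1,3-oxazolidin-2-one | C/C=C/C(=O)N1C(=O)OC[C@H]1c1ccccc1
F5 | step 2 | (4R)-3-{(3S)-3-[(1R)-4-ethoxy-3-methyl-2-oxocyclopent-3-en-1-yl]butanoyl}-4-phenyl-1,3-oxazolidin-2-one | O=C(C[C@H](C)[C@H]1CC(OCC)=C(C)C1=O)N1C(=O)OC[C@H]1c1ccccc1
F6 | step 2 | (5R)-3-ethoxy-5-[(2S)-4-hydroxybutan-2-yl]-2-methylcyclopent-2-en-1-one | OCC[C@H](C)[C@H]1CC(OCC)=C(C)C1=O
F7 | step 5 | (5R)-5-[(2S)-4,4-diethoxybutan-2-yl]-3-ethoxy-2-methyl-1-(3-methylbut-2-en-1-yl)cyclopent-2-en-1-ol | CCOC(OCC)C[C@H](C)[C@H]1CC(OCC)=C(C)C1(O)CC=C(C)C
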